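**The pool.** Each substrate put in stays as substrate, intermediate or product, so I follow the pool, substrate plus intermediate, which the second step drains.

    substrate + catalyst ⇌ catalyst + intermediate (K1 = 2.10, k1 = 34.8 M⁻¹ min⁻¹)
    reagent + catalyst + intermediate → catalyst + product (k2 = 28.1 M⁻² min⁻¹)

the same everywhere: reagent 0.0475 M; catalyst 0.17 mM

|  | substrate | remark | time |
|---|---|---|---|
| epsilon | 0.050 M | one stirred flow tank at steady state, fed with the mixture as stated, mean residence time 4.0 d |  |
| eta | 0.050 M | one stirred flow tank at steady state, fed with the mixture as stated, mean residence time 40.0 d |  |
| gamma | 0.050 M | everything together in a closed stirred flask, run for 4.0 d | 4.0 d |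
| delta | 0.050 M (fed, over 4.00 d) | all but substrate at the start; substrate goes in evenly over 4.00 d, the run ends at 4.0 d | 4.0 d |

1. the set-up with the highest amount of intermediate at the outlet or at the end, in percent of the substrate put in ("none" if the first two lie within 2 percentage points) (epsilon / eta / gamma / delta / none)
2. amount of intermediate at the outlet or at the end, in percent of the substrate put in, epsilon
3. amount of intermediate at the outlet or at the end, in percent of the substrate put in, eta
4. amount of intermediate at the outlet or at the end, in percent of the substrate put in, gamma
5. amount of intermediate at the outlet or at the end, in percent of the substrate put in, delta

- the stated concentrations are those of everything mixed, before any reaction; amounts are the same in each set-up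
- the feed brings no volume worth counting
- run time (gamma): 4.0 d

**Drain constant.** The first step relaxes in about 0.0795 d, and its equilibrium constant puts intermediate at a share 67.7% of the pool. The second step's constant times catalyst, reagent as charged and that share is the drain constant 0.221 d⁻¹. Its time, 4.52 d, is far longer than the relaxation, which makes the second step the rate-limiting step.

**Two neighbours.** Gamma and delta hold the same charge and end at the same time. In closed gamma, reagent falls with the pool and starts 5.00% lower than substrate, which makes it the limiting reagent. I drop that gap as a small correction, so the pool's part of its charge is one over one plus drain constant times contact time. Gamma's contact of 4.0 d gives 35.9%. Substrate fed evenly into delta has an average contact of 2.00 d, which is half the dosing time and shorter than gamma's contact, so I reckon 47.0%.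

**The tanks.** In a tank, one minus the pool's part equals drain constant times residence time times that part squared. This gives 43.3% for epsilon and 19.3% for eta. My winner is delta.

**The forecast.** It gives 42.5% for epsilon, 20.2% for eta, 36.5% for gamma and 47% for delta, and it names delta: “Delta wins because late-fed substrate has little time to go on to product”. Its figures differ from mine; its winner does not.

**The result.** The simulation gives 42.5% for epsilon, 20.2% for eta, 36.6% for gamma and 47.1% for delta, so delta leads. When delta's dose goes in over 30.0% of the run, the intermediate at the end stands at 39.3%. That dose has an average contact of 3.40 d, and the drain constant of 0.221 d⁻¹ over that contact gives 38.7%.

The rate constants were chosen freely; what happens was integrated by code.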